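## The problem

5'-Methoxy-integracin A (27) is an ester of two alkylresorcinol halves. Ring A is a benzoate with the ester carbon on C1, a free hydroxyl on C2, a methoxyl on C4 and the twelve-carbon chain A on C6; its carboxyl is esterified by C4 of an undecyl chain that ends in ring B, a 5-alkylresorcinol. This ester joins a 2,6-disubstituted benzoic acid to a secondary carbinol, the one bond that ordinary acylation forms badly, so it is best made before ring A exists. There are two stereocentres, C9 of chain A (the acetate) and C4 of the ester chain, both (R) and both propyl carbinols. They are thirteen bonds apart and each is insulated by seven or eight methylene groups, so neither can control the other and each must be bought or set by a reagent. Five oxygens have to be told apart: the C4 methyl ether, the hydrogen-bonded C2 phenol, the two ring B phenols, and an acetate that must sit on the aliphatic oxygen while three phenols stay free. The acetate and the aryl ester will not survive organometallic reagents, hydride or hot alkoxide, and the electron-rich rings dislike oxidants, so carbon–carbon bonds belong early and the acetate late. The enabling feature is the oxygen pattern of ring A: carboxyl carbon, C2–O and C4–O alternate with unoxygenated C3 and C5, and C6 carries a carbon chain. That is the imprint of a tetraketide, and breaking the C1–C6 ring bond unfolds ring A into a 3,5,7-trioxo ester of the ring B alcohol, with C2 and the C7 ketone placed for an aldol closure.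

## Retrosynthesis

**27 to 26.** The two O–benzyl bonds on ring B are cut last. Benzyl ethers are preferred to silyl or acetal groups because they pass through Grignard, palladium, thermolysis, carbonate and methanolic acid steps and leave under neutral hydrogenolysis, which touches neither the acetate nor the benzoate. The forward step only has to spare an alkyl benzoate that has no benzylic C–O bond.

**26 to 24 to 23.** The acetate C–O bond on C9 of chain A and the O–methyl bond on C4 of ring A are cut next, in that order. The acetate cannot precede any base- or nucleophile-mediated step, so it comes after methylation. Methylation is placed on 23 because there the three hydroxyls differ most in acidity: the 4-hydroxyl is free and para to the ester, the 2-hydroxyl is chelated, and the third is aliphatic. Acetylation is not asked to distinguish the alcohol from the chelated phenol. Both are acetylated to 25 and the activated aryl acetate is then solvolysed, giving 26.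

**23 to 22 to 20 (key disconnection).** The C1–C6 bond of ring A is cut; in the open chain this is the bond between C2 and the C7 carbonyl of the 3,5,7-trioxo ester 20. A cut at the ester C–O bond would instead demand esterification of a 2,6-disubstituted benzoic acid. A cut at the aryl–chain bond would demand a cross-coupling ortho to that ester. The aldol cut removes the whole arene with its substitution pattern and leaves a linear chain in which the ester already exists. The forward reaction must give aldol rather than Claisen closure, then lose one molecule of water and tautomerise to the arene. The acid used for the dehydration is also made to cleave the chain A silyl ether, so the silyl resorcylate 22 is passed through and 23 is isolated.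

**20 to 12 and 18.** The ester C–O bond of 20 is cut to the diketo-dioxinone 12 and the ring B alcohol 18. Forward, 12 opens thermally by a retro-[4+2] reaction to the acylketene 19, which 18 captures. This makes the hindered ester as an ordinary β-keto ester, with no coupling reagent and no base, and joins the two halves in one step. It requires that capture by a secondary alcohol outruns self-reaction of 19.

**12 to 10 and 7; 10 to 8.** The C6–C7 bond of the future keto ester is cut between the keto-dioxinone 10 and the Weinreb amide 7, a dianion acylation. 10 is one C-acetylation away from the commercial dioxinone 8. Building the polycarbonyl chain from the dioxinone end means that every 1,3-dicarbonyl unit arrives masked or as a stable enolate until the moment of cyclisation.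

**7 to 6 to 5 to 4 to 1 and 2.** The amide is taken back to the methyl ester 6, and that to the terminal alkene 5 by oxidative cleavage. The silyl ether 5 comes from the alcohol 4. 4 is cut at the C4–C5 bond of the tetradecenol into the Grignard reagent 3 of bromide 1 and the (R)-epoxide 2. The epoxide supplies the stereocentre, and attack at its CH2 terminus leaves the C–O bond untouched. The alkene is the masked carboxyl that lets a Grignard reagent be used.

**18 to 15 and 16; 15 to 13 and 2.** The aryl–CH2 bond of 18 is cut by hydroboration of the alkene 15 (to borane 17) and sp3–sp2 coupling with the aryl bromide 16. 15 is cut like 4, into the Grignard reagent 14 of bromide 13 and the same epoxide 2. Both stereocentres thus come from one purchased building block, each in a single step.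

## Roads not taken

**Alternative 1:** The cut is at the C–O bond of each propyl carbinol, traced to racemic 2-propylcyclohexanone A1. A Baeyer–Villiger monooxygenase (flavin, NADPH, O2) would insert oxygen on the propyl-bearing side of one enantiomer and give (S)-7-propyloxepan-2-one A2.
- Merits: the step is catalytic, uses air, has secure regiochemistry (the more substituted carbon migrates), and one lactone could feed both halves of the target.
- Weak points:
  - A kinetic resolution returns at most half the material unless A1 is racemised in the flask.
  - Opened A2 gives only five carbons between carbinol and arene. The ring B arm needs seven methylenes and chain A eight, so two different homologations follow.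
  - A2 is (S), whereas with the same substituent ranking both carbinols of 27 are (R). Each oxygen would have to be attached with inversion, or the slow-reacting enantiomer of A1 oxidised chemically.
  - Ring A and the hindered ester are not addressed at all.
- Comparison: at the stereocentre-forming event this road is greener and, at scale, probably cheaper than buying 2. Combined with a Mitsunobu esterification it would even turn the inversion into a way of making the hindered ester. The chosen plan answers with one step from 2 to each of 4 and 15, exact chain lengths from the start, and a key step that solves ring A and the ester together.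

**Alternative 2:** The cut is through two ring bonds of ring B. Dimethyl malonate A4 would add to the (E)-enone A3 and the methyl ketone enolate would close onto a malonate ester, giving the cyclohexanedione ester A5.
- Merits: the annulation is robust, cheap and free of transition metals, and the remote carbinol is not endangered.
- Weak points: ring B is the simplest part of 27. After A5 it still needs decarboxylation, dehydrogenation to the arene (often with halogen or heavy-metal oxidants that can also substitute the ring) and phenol protection. That is about five steps for what steps 7 and 8 do in two from a purchased arene. The difficult ring A is left untouched.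
- Comparison: this road avoids palladium, a costly aryl bromide and the hydroboration of a free alcohol, and is better in those respects. The chosen plan sets against this a shorter fragment synthesis and a key step aimed at the real difficulty.

**Alternative 3:** The cut is through the two ring A bonds that flank C1 and C6. The ynoate ester A6 of alcohol 18 would undergo thermal [4+2] cycloaddition with the Brassard-type diene A7; loss of methanol and silyl would give A8, which is identical with 26.
- Merits: the diene delivers the free 2-hydroxyl and the 4-methoxyl directly. The acetate can be in place from the start, and the ester is made at an unhindered sp-bound carboxyl. No selective methylation, no silyl group and no acetylation manoeuvre are needed, so on paper this road is shorter than the chosen one.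
- Weak points: a β-alkyl ynoate is a poor dienophile for such dienes. The reaction needs high temperature and an excess of a labile diene, open-chain Michael adducts and diene decomposition compete, and all of this happens at the last stage on the fully assembled ester.
- Comparison: the chosen plan is longer in the end game. In return its ring closure is intramolecular, runs at room temperature, is driven by aromatisation, and belongs to a reaction type established for 6-alkyl-2,4-dihydroxybenzoates of secondary alcohols.

Key step: step 10

## Route

Remark: both carbinol centres of the target are (R) by CIP analysis. Opening (R)-epoxide 2 at its CH2 terminus keeps the descriptor (R), because the new chain outranks propyl as the CH2O group did.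

Remark: aryl bromide 16 is taken as a purchasable compound.

Step 1
Reactants: 1 9-bromonon-1-ene; 2 (R)-1,2-epoxypentane
Product: 4 (R)-tetradec-13-en-4-ol, via non-8-enylmagnesium bromide 3 (not isolated)
Conditions: Mg, THF, rt; then CuI (10 mol %), 2, THF, −30 → 0 °C; aq. NH4Cl
Reagents that add atoms: none
Why: Copper-catalysed Grignard opening of a terminal epoxide at the unsubstituted carbon; the C–O bond of the stereocentre is not touched, so the (R) configuration of 2 is carried into 4.

Step 2
Reactants: 4 (R)-tetradec-13-en-4-ol
Product: 5 (R)-tert-butyldimethyl(tetradec-13-en-4-yloxy)silane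
Conditions: TBSCl, imidazole, DMF, rt
Reagents that add atoms: tert-butyldimethylsilyl chloride, CC(C)(C)[Si](C)(C)Cl
Why: Standard imidazole-promoted silylation of a secondary alcohol; the silyl ether masks the hydroxyl against the organometallic, enolate and acylketene steps ahead and is meant to fall in the acid finish of step 10.

Step 3
Reactants: 5 (R)-tert-butyldimethyl(tetradec-13-en-4-yloxy)silane
Product: 6 methyl (R)-10-((tert-butyldimethylsilyl)oxy)tridecanoate
Conditions: O3, NaOH (2.5 M in MeOH), CH2Cl2, −78 °C
Reagents that add atoms: ozone, [O-][O+]=O; methanol, CO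
Why: Ozonolysis of a terminal alkene in methanolic NaOH gives the methyl ester directly, the carbonyl oxide being trapped by methanol and the aldehyde being oxidised as its hemiacetal by further ozone; the silyl ether and the remote stereocentre are inert at −78 °C.

Step 4
Reactants: 6 methyl (R)-10-((tert-butyldimethylsilyl)oxy)tridecanoate
Product: 7 (R)-10-((tert-butyldimethylsilyl)oxy)-N-methoxy-N-methyltridecanamide
Conditions: MeNHOMe·HCl, iPrMgCl, THF, −20 → 0 °C
Reagents that add atoms: N,O-dimethylhydroxylamine hydrochloride, CNOC.Cl
Why: Aminolysis of the ester by the chloromagnesium amide made in the flask gives the Weinreb amide; the low temperature and the chelated adduct keep iPrMgCl from adding to the carbonyl.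

Step 5
Reactants: 8 2,2,6-trimethyl-4H-1,3-dioxin-4-one
Product: 10 2,2-dimethyl-6-(2-oxopropyl)-4H-1,3-dioxin-4-one, via lithium dienolate 9 (not isolated)
Conditions: LiHMDS (2 equiv), THF, −78 °C; AcCl (1 equiv), −78 °C; aq. NH4Cl
Reagents that add atoms: acetyl chloride, CC(Cl)=O
Why: Deprotonation at the 6-methyl group gives the vinylogous ester dienolate, which is C-acylated at the exocyclic carbon (Claisen-type acylation); the second equivalent of enolate takes up the acidic proton of the β-keto product.

Step 6
Reactants: 10 2,2-dimethyl-6-(2-oxopropyl)-4H-1,3-dioxin-4-one; 7 (R)-10-((tert-butyldimethylsilyl)oxy)-N-methoxy-N-methyltridecanamide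
Product: 12 (R)-6-(13-((tert-butyldimethylsilyl)oxy)-2,4-dioxohexadecyl)-2,2-dimethyl-4H-1,3-dioxin-4-one, via dioxinone dianion 11 (not isolated)
Conditions: 10 (2 equiv), LDA (4 equiv), THF, −78 °C; then 7, −78 → −20 °C; aq. NH4Cl
Reagents that add atoms: none
Why: The dianion of the β-keto dioxinone is acylated at its terminal carbon, the more basic site, by the Weinreb amide (dianion Claisen condensation); the chelated adduct releases the 1,3-diketone only on quench, so no second addition occurs.

Step 7
Reactants: 13 6-bromohex-1-ene; 2 (R)-1,2-epoxypentane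
Product: 15 (R)-undec-10-en-4-ol, via hex-5-enylmagnesium bromide 14 (not isolated)
Conditions: Mg, THF, rt; then CuI (10 mol %), 2, THF, −30 → 0 °C; aq. NH4Cl
Reagents that add atoms: none
Why: The same copper-catalysed Grignard opening of the epoxide at its CH2 terminus as in step 1; the stereocentre is not involved and stays (R).

Step 8
Reactants: 15 (R)-undec-10-en-4-ol; 16 1,3-bis(benzyloxy)-5-bromobenzene
Product: 18 (R)-11-(3,5-bis(benzyloxy)phenyl)undecan-4-ol, via B-alkyl-9-BBN adduct 17 (not isolated)
Conditions: 9-BBN (2.2 equiv), THF, 0 °C → rt; then 16, PdCl2(dppf) (5 mol %), aq. K3PO4, THF/DMF, 60 °C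
Reagents that add atoms: none
Why: Anti-Markovnikov hydroboration of the terminal alkene followed by B-alkyl Suzuki–Miyaura coupling forms the sp3–sp2 bond; the second equivalent of 9-BBN allows for the free hydroxyl, whose borinate is hydrolysed by the aqueous base.

Step 9
Reactants: 12 (R)-6-(13-((tert-butyldimethylsilyl)oxy)-2,4-dioxohexadecyl)-2,2-dimethyl-4H-1,3-dioxin-4-one; 18 (R)-11-(3,5-bis(benzyloxy)phenyl)undecan-4-ol
Product: 20 (R)-11-(3,5-bis(benzyloxy)phenyl)undecan-4-yl (R)-16-((tert-butyldimethylsilyl)oxy)-3,5,7-trioxononadecanoate, via acylketene 19 (not isolated)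
Conditions: toluene, 110 °C; solvent removed, used crude
Reagents that add atoms: none
Why: Heating the dioxinone causes a retro-hetero-Diels–Alder loss of acetone, and the acylketene is captured by the secondary alcohol to give the β-keto ester without coupling reagent or base; neither carbinol centre nor the silyl and benzyl ethers are at risk.

Step 10
Reactants: 20 (R)-11-(3,5-bis(benzyloxy)phenyl)undecan-4-yl (R)-16-((tert-butyldimethylsilyl)oxy)-3,5,7-trioxononadecanoate
Product: 23 (R)-11-(3,5-bis(benzyloxy)phenyl)undecan-4-yl 2,4-dihydroxy-6-((R)-9-hydroxydodecyl)benzoate, via cyclic aldol adduct 21 (not isolated), via silyl resorcylate 22 (not isolated)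
Conditions: K2CO3, iPrOH/CH2Cl2, rt; then HCl (1.25 M in MeOH), rt
Reagents that add atoms: none
Why: Carbonate reversibly forms the enolate at C2, flanked by the ester and the C3 ketone, and this carbon adds to the C7 ketone to form the C2–C7 bond (C1–C6 of ring A) and the cyclic aldol 21. The closure is 6-exo-trig and is allowed whether the doubly stabilised enolate is counted as enolendo through the C3 ketone or enolexo through the ester. Acid then removes the tertiary C7 hydroxyl as the single molecule of water that is lost, and tautomerisation of the C3 and C5 carbonyls to phenols makes ring A aromatic (22), which renders the sequence irreversible. The closest known reaction type is the biomimetic aldol aromatisation of 3,5,7-triketo esters, obtained by acylketene capture, to 6-alkyl-2,4-dihydroxybenzoates. No stereocentre is created: the ring centres of 21 are erased on aromatisation, and the two (R) carbinols are remote and only spectators. The step needs aldol closure to beat Claisen closure (C6 onto the ester carbonyl, which would expel 18 and give an acylphloroglucinol) and O-cyclisation to pyrones. A weak carbonate base in a non-nucleophilic alcohol, the poor leaving-group ability of a hindered secondary alkoxide and the deactivation of the ester carbonyl within the enolised β-keto ester favour the aldol, and the base stage is completed before acid is added so that acid-mediated 4-pyranone formation from open-chain material cannot compete. The same methanolic HCl cleaves the secondary silyl ether of 22 to give 23, while the 2,6-disubstituted benzoate and the benzyl ethers are inert to it.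

Step 11
Reactants: 23 (R)-11-(3,5-bis(benzyloxy)phenyl)undecan-4-yl 2,4-dihydroxy-6-((R)-9-hydroxydodecyl)benzoate
Product: 24 (R)-11-(3,5-bis(benzyloxy)phenyl)undecan-4-yl 2-hydroxy-6-((R)-9-hydroxydodecyl)-4-methoxybenzoate
Conditions: MeI (1.1 equiv), K2CO3, acetone, rt
Reagents that add atoms: iodomethane, CI
Why: Williamson methylation under weak base takes place at the 4-hydroxyl, the most acidic (para to the ester carbonyl) and not hydrogen-bonded; the 2-hydroxyl is held by the ester carbonyl and the aliphatic alcohol is not deprotonated by carbonate.

Step 12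
Reactants: 24 (R)-11-(3,5-bis(benzyloxy)phenyl)undecan-4-yl 2-hydroxy-6-((R)-9-hydroxydodecyl)-4-methoxybenzoate
Product: 26 (R)-11-(3,5-bis(benzyloxy)phenyl)undecan-4-yl 2-((R)-9-acetoxydodecyl)-6-hydroxy-4-methoxybenzoate, via diacetate 25 (not isolated)
Conditions: Ac2O (excess), pyridine, DMAP (cat.), CH2Cl2, rt; concentrate; then NH4OAc, MeOH/H2O, rt
Reagents that add atoms: acetic anhydride, CC(=O)OC(C)=O
Why: DMAP-catalysed acetylation with excess anhydride takes both the secondary alcohol and the chelated phenol to 25; the aryl acetate, an activated ester ortho to the benzoate carbonyl, is then solvolysed selectively while the secondary alkyl acetate and the hindered benzoate stay intact, and the carbinol keeps its (R) configuration because only its O–H bond is changed.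

Step 13
Reactants: 26 (R)-11-(3,5-bis(benzyloxy)phenyl)undecan-4-yl 2-((R)-9-acetoxydodecyl)-6-hydroxy-4-methoxybenzoate
Product: 27 5'-methoxy-integracin A, (R)-11-(3,5-dihydroxyphenyl)undecan-4-yl 2-((R)-9-acetoxydodecyl)-6-hydroxy-4-methoxybenzoate
Conditions: H2 (1 atm), 10% Pd/C, EtOAc, rt
Reagents that add atoms: none
Why: Hydrogenolysis of the two aryl benzyl ethers; the alkyl benzoate has no benzylic C–O bond, and the acetate, the methyl ether and both stereocentres are inert under one atmosphere of hydrogen.

## Compound list

1 | 9-bromonon-1-ene | C=CCCCCCCCBr | starting material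
2 | (R)-1,2-epoxypentane | CCC[C@@H]1CO1 | starting material
3 | non-8-enylmagnesium bromide | C=CCCCCCCC[Mg]Br | intermediate
4 | (R)-tetradec-13-en-4-ol | CCC[C@H](CCCCCCCCC=C)O | intermediate
5 | (R)-tert-butyldimethyl(tetradec-13-en-4-yloxy)silane | CCC[C@H](CCCCCCCCC=C)O[Si](C)(C)C(C)(C)C | intermediate
6 | methyl (R)-10-((tert-butyldimethylsilyl)oxy)tridecanoate | CCC[C@H](CCCCCCCCC(=O)OC)O[Si](C)(C)C(C)(C)C | intermediate
7 | (R)-10-((tert-butyldimethylsilyl)oxy)-N-methoxy-N-methyltridecanamide | CCC[C@H](CCCCCCCCC(=O)N(C)OC)O[Si](C)(C)C(C)(C)C | intermediate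
8 | 2,2,6-trimethyl-4H-1,3-dioxin-4-one | CC1=CC(=O)OC(C)(C)O1 | starting material
9 | lithium dienolate of 8 (lithium 2,2-dimethyl-6-methylene-6H-1,3-dioxin-4-olate) | [Li+].C=C1C=C([O-])OC(C)(C)O1 | intermediate
10 | 2,2-dimethyl-6-(2-oxopropyl)-4H-1,3-dioxin-4-one | CC(=O)CC1=CC(=O)OC(C)(C)O1 | intermediate
11 | dilithium dianion of 10 | [Li+].[Li+].C=C([O-])C=C1C=C([O-])OC(C)(C)O1 | intermediate
12 | (R)-6-(13-((tert-butyldimethylsilyl)oxy)-2,4-dioxohexadecyl)-2,2-dimethyl-4H-1,3-dioxin-4-one | CCC[C@H](CCCCCCCCC(=O)CC(=O)CC1=CC(=O)OC(C)(C)O1)O[Si](C)(C)C(C)(C)C | intermediate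
13 | 6-bromohex-1-ene | C=CCCCCBr | starting material
14 | hex-5-enylmagnesium bromide | C=CCCCC[Mg]Br | intermediate
15 | (R)-undec-10-en-4-ol | CCC[C@H](CCCCCC=C)O | intermediate
16 | 1,3-bis(benzyloxy)-5-bromobenzene | Brc1cc(OCc2ccccc2)cc(OCc2ccccc2)c1 | starting material
17 | (R)-11-(9-borabicyclo[3.3.1]nonan-9-yl)undecan-4-ol | CCC[C@H](CCCCCCCB1C2CCCC1CCC2)O | intermediate
18 | (R)-11-(3,5-bis(benzyloxy)phenyl)undecan-4-ol | CCC[C@H](CCCCCCCc1cc(OCc2ccccc2)cc(OCc2ccccc2)c1)O | intermediate
19 | (R)-16-((tert-butyldimethylsilyl)oxy)-3,5,7-trioxononadec-1-en-1-one (acylketene) | CCC[C@H](CCCCCCCCC(=O)CC(=O)CC(=O)C=C=O)O[Si](C)(C)C(C)(C)C | intermediate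
20 | (R)-11-(3,5-bis(benzyloxy)phenyl)undecan-4-yl (R)-16-((tert-butyldimethylsilyl)oxy)-3,5,7-trioxononadecanoate | CCC[C@H](CCCCCCCCC(=O)CC(=O)CC(=O)CC(=O)O[C@H](CCC)CCCCCCCc1cc(OCc2ccccc2)cc(OCc2ccccc2)c1)O[Si](C)(C)C(C)(C)C | intermediate
21 | (R)-11-(3,5-bis(benzyloxy)phenyl)undecan-4-yl 2-((R)-9-((tert-butyldimethylsilyl)oxy)dodecyl)-2-hydroxy-4,6-dioxocyclohexane-1-carboxylate (ring centres as a mixture) | CCC[C@H](CCCCCCCCC1(O)CC(=O)CC(=O)C1C(=O)O[C@H](CCC)CCCCCCCc2cc(OCc3ccccc3)cc(OCc3ccccc3)c2)O[Si](C)(C)C(C)(C)C | intermediate
22 | (R)-11-(3,5-bis(benzyloxy)phenyl)undecan-4-yl 2-((R)-9-((tert-butyldimethylsilyl)oxy)dodecyl)-4,6-dihydroxybenzoate | CCC[C@H](CCCCCCCCc1cc(O)cc(O)c1C(=O)O[C@H](CCC)CCCCCCCc1cc(OCc2ccccc2)cc(OCc2ccccc2)c1)O[Si](C)(C)C(C)(C)C | intermediate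
23 | (R)-11-(3,5-bis(benzyloxy)phenyl)undecan-4-yl 2,4-dihydroxy-6-((R)-9-hydroxydodecyl)benzoate | CCC[C@H](CCCCCCCCc1cc(O)cc(O)c1C(=O)O[C@H](CCC)CCCCCCCc1cc(OCc2ccccc2)cc(OCc2ccccc2)c1)O | intermediate
24 | (R)-11-(3,5-bis(benzyloxy)phenyl)undecan-4-yl 2-hydroxy-6-((R)-9-hydroxydodecyl)-4-methoxybenzoate | CCC[C@H](CCCCCCCCc1cc(OC)cc(O)c1C(=O)O[C@H](CCC)CCCCCCCc1cc(OCc2ccccc2)cc(OCc2ccccc2)c1)O | intermediate
25 | (R)-11-(3,5-bis(benzyloxy)phenyl)undecan-4-yl 2-acetoxy-6-((R)-9-acetoxydodecyl)-4-methoxybenzoate | CCC[C@H](CCCCCCCCc1cc(OC)cc(OC(C)=O)c1C(=O)O[C@H](CCC)CCCCCCCc1cc(OCc2ccccc2)cc(OCc2ccccc2)c1)OC(C)=O | intermediate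
26 | (R)-11-(3,5-bis(benzyloxy)phenyl)undecan-4-yl 2-((R)-9-acetoxydodecyl)-6-hydroxy-4-methoxybenzoate | CCC[C@H](CCCCCCCCc1cc(OC)cc(O)c1C(=O)O[C@H](CCC)CCCCCCCc1cc(OCc2ccccc2)cc(OCc2ccccc2)c1)OC(C)=O | intermediate
27 | 5'-methoxy-integracin A, (R)-11-(3,5-dihydroxyphenyl)undecan-4-yl 2-((R)-9-acetoxydodecyl)-6-hydroxy-4-methoxybenzoate | CCC[C@H](CCCCCCCCc1cc(OC)cc(O)c1C(=O)O[C@H](CCC)CCCCCCCc1cc(O)cc(O)c1)OC(C)=O | target

## Step count and risks

Total: 13 steps. Longest linear sequence: 10 steps (1, 2, 3, 4, 6, 9, 10, 11, 12, 13). Step 5 and steps 7–8 are side branches.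

**Step 10 (key step).** Three things may go wrong.
- Claisen closure or O-cyclisation to pyrones may compete with the aldol, because the most acidic sites of 20 are C4 and C6, not C2.
- Dehydration of the aldol may stall under the base.
- Desilylation may stop short and leave a mixture of silyl ether and alcohol. This is curable by longer acid exposure, and the route is indifferent to when the silyl group falls, since step 11 does not touch an aliphatic hydroxyl.

Fallback, setting out from 12: the ring is closed before the ester is made. Et3N in CH2Cl2 with a mild acid finish that keeps the silyl ether should aromatise 12 to 5-((R)-9-((tert-butyldimethylsilyl)oxy)dodecyl)-7-hydroxy-2,2-dimethyl-4H-benzo[d][1,3]dioxin-4-one F1. No alkoxide can leave from F1's precursor, so Claisen closure is excluded. Methylation (MeI, K2CO3) gives 5-((R)-9-((tert-butyldimethylsilyl)oxy)dodecyl)-7-methoxy-2,2-dimethyl-4H-benzo[d][1,3]dioxin-4-one F2. The alkoxide of 18, sodium (R)-11-(3,5-bis(benzyloxy)phenyl)undecan-4-olate F3 (NaHMDS, THF), opens the benzodioxinone with loss of acetone to (R)-11-(3,5-bis(benzyloxy)phenyl)undecan-4-yl 2-((R)-9-((tert-butyldimethylsilyl)oxy)dodecyl)-6-hydroxy-4-methoxybenzoate F4. Methanolic HCl then brings the route back at 24.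

**Step 9.** Capture of the acylketene by a hindered secondary alcohol may be outrun by attack of the ketene's own enol oxygen (lactonisation to a hydroxypyrone) or by ketene dimerisation, since 19 carries a 1,3-diketone. Fallback: the detour described for step 10, from 12 through the benzodioxinone F1, its methyl ether F2 and the silyl ether F4 back to 24. It replaces ketene capture by alkoxide opening and makes no compound beyond those already labelled.

**Step 6.** Proton transfer from the α-CH2 of the amide to the dianion, or quenching of the dianion by the acidic product, may leave the acylation incomplete. Fallback, setting out from 5: ozonolysis with reductive work-up (O3, CH2Cl2, −78 °C; PPh3) should give (R)-10-((tert-butyldimethylsilyl)oxy)tridecanal F5. Aldol addition of dianion 11 to F5 gives 6-((13R)-13-((tert-butyldimethylsilyl)oxy)-4-hydroxy-2-oxohexadecyl)-2,2-dimethyl-4H-1,3-dioxin-4-one F6 as both C4 epimers. Dess–Martin oxidation brings the route back at 12.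

**Step 8.** Consumption of 9-BBN by the free hydroxyl may leave hydroboration incomplete, and slow transmetallation may allow β-hydride elimination or protodeboronation of the alkylborane. Fallback, setting out from 16 (it replaces steps 7 and 8): magnesium insertion gives 3,5-bis(benzyloxy)phenylmagnesium bromide F7. Coupling with an excess of 1,6-dibromohexane under Li2CuCl4 catalysis gives 1,3-bis(benzyloxy)-5-(6-bromohexyl)benzene F8. Its Grignard reagent, 6-(3,5-bis(benzyloxy)phenyl)hexylmagnesium bromide F9, opens epoxide 2 under CuI catalysis as in step 1 and brings the route back at 18.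

**Step 12.** Acetylation of the chelated phenol may be incomplete, or the solvolysis may not discriminate sharply enough and erode the alkyl acetate, so that mixtures result. Fallback, setting out from 24: benzylation of the chelated phenol (BnBr, K2CO3, DMF, 60 °C; the aliphatic alcohol is not alkylated by carbonate) gives (R)-11-(3,5-bis(benzyloxy)phenyl)undecan-4-yl 2-(benzyloxy)-6-((R)-9-hydroxydodecyl)-4-methoxybenzoate F10. Acetylation (Ac2O, pyridine, DMAP) gives (R)-11-(3,5-bis(benzyloxy)phenyl)undecan-4-yl 2-((R)-9-acetoxydodecyl)-6-(benzyloxy)-4-methoxybenzoate F11. Hydrogenolysis of all three benzyl ethers brings the route back at 27.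

## Further compounds

F1 | step 10 | 5-((R)-9-((tert-butyldimethylsilyl)oxy)dodecyl)-7-hydroxy-2,2-dimethyl-4H-benzo[d][1,3]dioxin-4-one | CCC[C@H](CCCCCCCCc1cc(O)cc2OC(C)(C)OC(=O)c12)O[Si](C)(C)C(C)(C)C
F2 | step 10 | 5-((R)-9-((tert-butyldimethylsilyl)oxy)dodecyl)-7-methoxy-2,2-dimethyl-4H-benzo[d][1,3]dioxin-4-one | CCC[C@H](CCCCCCCCc1cc(OC)cc2OC(C)(C)OC(=O)c12)O[Si](C)(C)C(C)(C)C
F3 | step 10 | sodium (R)-11-(3,5-bis(benzyloxy)phenyl)undecan-4-olate | [Na+].CCC[C@H](CCCCCCCc1cc(OCc2ccccc2)cc(OCc2ccccc2)c1)[O-]
F4 | step 10 | (R)-11-(3,5-bis(benzyloxy)phenyl)undecan-4-yl 2-((R)-9-((tert-butyldimethylsilyl)oxy)dodecyl)-6-hydroxy-4-methoxybenzoate | CCC[C@H](CCCCCCCCc1cc(OC)cc(O)c1C(=O)O[C@H](CCC)CCCCCCCc1cc(OCc2ccccc2)cc(OCc2ccccc2)c1)O[Si](C)(C)C(C)(C)C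
F0 | step 9 | none | none
F5 | step 6 | (R)-10-((tert-butyldimethylsilyl)oxy)tridecanal | CCC[C@H](CCCCCCCCC=O)O[Si](C)(C)C(C)(C)C
F6 | step 6 | 6-((13R)-13-((tert-butyldimethylsilyl)oxy)-4-hydroxy-2-oxohexadecyl)-2,2-dimethyl-4H-1,3-dioxin-4-one (C4 epimers) | CCC[C@H](CCCCCCCCC(O)CC(=O)CC1=CC(=O)OC(C)(C)O1)O[Si](C)(C)C(C)(C)C
F7 | step 8 | 3,5-bis(benzyloxy)phenylmagnesium bromide | Br[Mg]c1cc(OCc2ccccc2)cc(OCc2ccccc2)c1
F8 | step 8 | 1,3-bis(benzyloxy)-5-(6-bromohexyl)benzene | BrCCCCCCc1cc(OCc2ccccc2)cc(OCc2ccccc2)c1
F9 | step 8 | 6-(3,5-bis(benzyloxy)phenyl)hexylmagnesium bromide | Br[Mg]CCCCCCc1cc(OCc2ccccc2)cc(OCc2ccccc2)c1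
F10 | step 12 | (R)-11-(3,5-bis(benzyloxy)phenyl)undecan-4-yl 2-(benzyloxy)-6-((R)-9-hydroxydodecyl)-4-methoxybenzoate | CCC[C@H](CCCCCCCCc1cc(OC)cc(OCc2ccccc2)c1C(=O)O[C@H](CCC)CCCCCCCc1cc(OCc2ccccc2)cc(OCc2ccccc2)c1)O
F11 | step 12 | (R)-11-(3,5-bis(benzyloxy)phenyl)undecan-4-yl 2-((R)-9-acetoxydodecyl)-6-(benzyloxy)-4-methoxybenzoate | CCC[C@H](CCCCCCCCc1cc(OC)cc(OCc2ccccc2)c1C(=O)O[C@H](CCC)CCCCCCCc1cc(OCc2ccccc2)cc(OCc2ccccc2)c1)OC(C)=O
A1 | alternative 1 | racemic 2-propylcyclohexanone | CCCC1CCCCC1=O
A2 | alternative 1 | (S)-7-propyloxepan-2-one | CCC[C@H]1CCCCC(=O)O1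
A3 | alternative 2 | (R,E)-12-((tert-butyldimethylsilyl)oxy)pentadec-3-en-2-one | CCC[C@@H](O[Si](C)(C)C(C)(C)C)CCCCCCC/C=C/C(C)=O
A4 | alternative 2 | dimethyl malonate | COC(=O)CC(=O)OC
A5 | alternative 2 | methyl 6-((R)-8-((tert-butyldimethylsilyl)oxy)undecyl)-2,4-dioxocyclohexane-1-carboxylate (ring centres as a mixture) | CCC[C@@H](O[Si](C)(C)C(C)(C)C)CCCCCCCC1CC(=O)CC(=O)C1C(=O)OC
A6 | alternative 3 | (R)-11-(3,5-bis(benzyloxy)phenyl)undecan-4-yl (R)-12-acetoxypentadec-2-ynoate | CCC[C@H](CCCCCCCCC#CC(=O)O[C@H](CCC)CCCCCCCc1cc(OCc2ccccc2)cc(OCc2ccccc2)c1)OC(C)=O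
A7 | alternative 3 | 1,3-dimethoxy-1-(trimethylsilyloxy)buta-1,3-diene | C=C(OC)C=C(OC)O[Si](C)(C)C
A8 | alternative 3 | (R)-11-(3,5-bis(benzyloxy)phenyl)undecan-4-yl 2-((R)-9-acetoxydodecyl)-6-hydroxy-4-methoxybenzoate (identical with 26) | CCC[C@H](CCCCCCCCc1cc(OC)cc(O)c1C(=O)O[C@H](CCC)CCCCCCCc1cc(OCc2ccccc2)cc(OCc2ccccc2)c1)OC(C)=O
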